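**Plan**

- Enabling feature: ring C (O1–C2–C3–C4–C4a–C8a) is the carba-analogue of a salicylic acid acetal. With oxygen in place of C3H2 it would be a 1,3-benzodioxin-4-one, and C2 carries the 4-oxygenated ring B aryl, which stabilises an O1=C2 oxocarbenium ion.
- Retrosynthesis: cut C2–C3 (back to a racemic 4-methylene-1,3-benzodioxine with O3 where C3 will be), then the exocyclic C4=CH2 (back to the lactone), then the acetal bonds C2–O1 and C2–O3 (ring A salicylic acid plus ring B aldehyde), and last the two aryl–prenyl bonds.
- Forward: the ring A acid (steps 1–4) and the ring B aldehyde (steps 5–6) are made separately, joined as the benzodioxinone (step 7), methylenated (step 8), rearranged so that ring C closes (step 9) and desilylated (step 10).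
- Stereochemistry: C2 is the only stereocentre. It is set (S) in step 9 by a chiral Brønsted acid acting on a planar cation, so the racemic acetal centre of the precursor does not matter.

Key step: step 9

The enantiomer of the chiral acid that gives the (2S) series is used in step 9; the first run shows which one this is.

TBS = tert-butyldimethylsilyl; prenyl = 3-methylbut-2-en-1-yl.

**Route**

Step 1
Reactants: 1 2,4,6-trihydroxybenzoic acid (used as the commercial monohydrate)
Product: 2 prop-2-en-1-yl (allyl) 2,4,6-trihydroxybenzoate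
Conditions: allyl bromide, KHCO3, DMF, rt
Reagents that add atoms: allyl bromide, C=CCBr
Why: SN2 O-alkylation of the carboxylate is the only reaction open under bicarbonate, which deprotonates the strongly acidic carboxyl group but not the phenols and keeps the acid as its salt at room temperature, so the decarboxylation to which the free acid is prone on heating is avoided.

Step 2
Reactants: 2 allyl 2,4,6-trihydroxybenzoate; 3 1-bromo-3-methylbut-2-ene (prenyl bromide)
Product: 4 allyl 2,4,6-trihydroxy-3-(3-methylbut-2-en-1-yl)benzoate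
Conditions: DBU, THF, 0 °C to rt
Reagents that add atoms: none
Why: Base-mediated C-alkylation of the phloroglucinol-type phenoxide (attack through a ring carbon, then re-aromatisation) is the usual way to C-prenylate acylphloroglucinols, and because C3 and C5 of 2 are equivalent the mono-C-prenyl product is a single regioisomer, with O-prenyl and diprenyl by-products removed by chromatography.

Step 3
Reactants: 4 allyl 2,4,6-trihydroxy-3-prenylbenzoate
Product: 5 allyl 4,6-bis[(tert-butyldimethylsilyl)oxy]-2-hydroxy-3-(3-methylbut-2-en-1-yl)benzoate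
Conditions: TBSCl (2.1 equiv), imidazole, CH2Cl2, 0 °C
Reagents that add atoms: tert-butyldimethylsilyl chloride (TBSCl), CC(C)(C)[Si](C)(C)Cl
Why: Regioselective silyl ether formation is expected because the non-chelated, most acidic 4-OH reacts first and, of the two ester-chelated hydroxyls, the 6-OH (next to an aryl H) is much more accessible to the bulky silyl chloride than the 2-OH wedged between the prenyl chain and the ester, the pattern seen in partial protection of 3-substituted acylphloroglucinols.

Step 4
Reactants: 5 allyl 4,6-bis(TBS-oxy)-2-hydroxy-3-prenylbenzoate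
Product: 6 4,6-bis[(tert-butyldimethylsilyl)oxy]-2-hydroxy-3-(3-methylbut-2-en-1-yl)benzoic acid
Conditions: Pd(PPh3)4 (cat.), morpholine, THF, rt; pH 4 citrate work-up
Reagents that add atoms: none
Why: Tsuji–Trost deallylation, in which zerovalent palladium ionises the allyl ester to a π-allyl complex that morpholine captures, frees the acid under neutral conditions that leave the aryl silyl ethers, the prenyl alkene and the phenol alone, whereas saponification of a simple alkyl ester would strip the silyl groups.

Step 5
Reactants: 7 4-hydroxybenzaldehyde; 3 1-bromo-3-methylbut-2-ene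
Product: 8 4-hydroxy-3-(3-methylbut-2-en-1-yl)benzaldehyde
Conditions: KOH, H2O, rt
Reagents that add atoms: none
Why: ortho C-alkylation of the phenoxide in water, where hydrogen bonding to the phenoxide oxygen disfavours O-alkylation and the para position is blocked by the formyl group, is the established one-step access to this aldehyde, the O-prenyl ether by-product being separated.

Step 6
Reactants: 8 4-hydroxy-3-prenylbenzaldehyde
Product: 9 4-[(tert-butyldimethylsilyl)oxy]-3-(3-methylbut-2-en-1-yl)benzaldehyde
Conditions: TBSCl, imidazole, DMF, rt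
Reagents that add atoms: tert-butyldimethylsilyl chloride (TBSCl), CC(C)(C)[Si](C)(C)Cl
Why: Standard imidazole-promoted silylation of a phenol, giving the silyl ether that later acts as the electron donor stabilising the C2 cation.

Step 7
Reactants: 6 4,6-bis(TBS-oxy)-2-hydroxy-3-prenylbenzoic acid; 9 4-(TBS-oxy)-3-prenylbenzaldehyde
Product: 11 racemic 5,7-bis[(tert-butyldimethylsilyl)oxy]-2-{4-[(tert-butyldimethylsilyl)oxy]-3-(3-methylbut-2-en-1-yl)phenyl}-8-(3-methylbut-2-en-1-yl)-4H-1,3-benzodioxin-4-one, via bis-trimethylsilyl derivative 10 (not isolated)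
Conditions: (Me3Si)2NH, THF, rt, then evaporation; 9, Me3SiOTf (10 mol %), 2,6-di-tert-butyl-4-methylpyridine (cat.), CH2Cl2, −78 to −20 °C; pyridine quench
Reagents that add atoms: none
Why: Me3SiOTf-catalysed silyl-transfer acetalisation, the condensation routinely used to turn bis-silylated β-hydroxy acids and aldehydes into 1,3-dioxan-4-ones, should work because the activated electron-rich aldehyde is attacked by the silyl ester and the resulting acyloxy-stabilised benzylic cation is closed by the ortho silyl ether with loss of (Me3Si)2O, giving the acetal centre C2 as a racemate, which is of no consequence.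

Step 8
Reactants: 11 racemic benzodioxinone
Product: 12 racemic 5,7-bis[(tert-butyldimethylsilyl)oxy]-2-{4-[(tert-butyldimethylsilyl)oxy]-3-(3-methylbut-2-en-1-yl)phenyl}-4-methylidene-8-(3-methylbut-2-en-1-yl)-4H-1,3-benzodioxine
Conditions: Cp2TiMe2 (3 equiv), toluene/THF, 65 °C, dark; filtration through basic alumina (Et3N-treated)
Reagents that add atoms: dimethyltitanocene (Cp2TiMe2), C[Ti](C)(C1C=CC=C1)C1C=CC=C1
Why: Petasis methylenation, in which Cp2Ti=CH2 generated thermally from Cp2TiMe2 converts the lactone carbonyl into the exocyclic enol ether through an oxatitanacyclobutane and not a free tetrahedral alkoxide (which would expel the acetal), is neutral and not Lewis acidic, so the silyl ethers, the acetal and the prenyl alkenes should survive as they do with 1,3-dioxan-4-ones.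

Step 9
Reactants: 12 racemic 4-methylidene-1,3-benzodioxine
Product: 13 (2S)-5,7-bis[(tert-butyldimethylsilyl)oxy]-2-{4-[(tert-butyldimethylsilyl)oxy]-3-(3-methylbut-2-en-1-yl)phenyl}-8-(3-methylbut-2-en-1-yl)-2,3-dihydro-4H-chromen-4-one
Conditions: the appropriate enantiomer of IDPi acid (BINOL-derived N,N′-bis(triflyl) imidodiphosphorimidate, 3,3′-bis[3,5-bis(trifluoromethyl)phenyl] groups; 5 mol %), 5 Å molecular sieves, toluene, −40 °C; Et3N quench
Reagents that add atoms: none
Why: Proposed new method: the chiral acid protonates the enol-acetal oxygen O3 of either enantiomer of 12 (protonation at the exocyclic carbon leads, after fragmentation and re-enolisation, to the same species), the C2–O3 bond breaks, and an achiral pair of a C4 enol and an O1=C2 oxocarbenium ion, both held on ring A and the cation stabilised by the 4′-silyloxy group of ring B, sits in the chiral anion until the enol carbon adds to C2, the former O3 becomes the C4 carbonyl oxygen and the proton returns to the catalyst. The closest known reactions are the Me2AlCl-promoted Petasis–Ferrier rearrangement of 4-methylene-1,3-dioxanes to tetrahydropyran-4-ones and the chiral phosphoric acid catalysed aza-Petasis–Ferrier rearrangement of hemiaminal vinyl ethers, which share the ionisation–recombination sequence but not the benzo-fused O,O-acetal under purely Brønsted acid catalysis. Ring C closes in a 6-(enolendo)-endo-trig mode, with the enol bond C3=C4 and the cationic bond O1=C2 both inside the new six-membered ring. The C2 stereocentre is set by the confined counter-anion, which hydrogen-bonds the enol OH and covers one face of the planar oxocarbenium ion, so both enantiomers of the acetal converge on the (2S)-ketone. The step needs enantioface selection at C2 and chemoselective ionisation of the enol acetal beside two prenyl alkenes; the first rests on the tight ion pair in toluene at low temperature, the second on the much higher basicity of the enol acetal, on silylation of every phenol (no OH can trap a prenyl cation as a chroman) and on molecular sieves that exclude hydrolysis.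

Step 10
Reactants: 13 (2S)-tri-O-TBS flavanone
Product: 14 euchrestaflavanone A, (2S)-5,7-dihydroxy-2-[4-hydroxy-3-(3-methylbut-2-en-1-yl)phenyl]-8-(3-methylbut-2-en-1-yl)-2,3-dihydro-4H-chromen-4-one
Conditions: HF·pyridine, pyridine, THF, 0 °C to rt; pH 7 buffer work-up
Reagents that add atoms: none
Why: Fluoride-mediated cleavage of the three aryl silyl ethers in a pyridine-buffered, mildly acidic medium avoids the base-induced ring opening to the chalcone that would racemise C2 and is too weakly acidic to cyclise the prenyl groups onto the liberated ortho phenols.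

**Compound list**

1 | 2,4,6-trihydroxybenzoic acid | O=C(O)c1c(O)cc(O)cc1O | starting material
2 | allyl 2,4,6-trihydroxybenzoate | C=CCOC(=O)c1c(O)cc(O)cc1O | intermediate
3 | 1-bromo-3-methylbut-2-ene (prenyl bromide) | CC(C)=CCBr | starting material
4 | allyl 2,4,6-trihydroxy-3-(3-methylbut-2-en-1-yl)benzoate | C=CCOC(=O)c1c(O)cc(O)c(CC=C(C)C)c1O | intermediate
5 | allyl 4,6-bis[(tert-butyldimethylsilyl)oxy]-2-hydroxy-3-(3-methylbut-2-en-1-yl)benzoate | C=CCOC(=O)c1c(O[Si](C)(C)C(C)(C)C)cc(O[Si](C)(C)C(C)(C)C)c(CC=C(C)C)c1O | intermediate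
6 | 4,6-bis[(tert-butyldimethylsilyl)oxy]-2-hydroxy-3-(3-methylbut-2-en-1-yl)benzoic acid | O=C(O)c1c(O[Si](C)(C)C(C)(C)C)cc(O[Si](C)(C)C(C)(C)C)c(CC=C(C)C)c1O | intermediate
7 | 4-hydroxybenzaldehyde | O=Cc1ccc(O)cc1 | starting material
8 | 4-hydroxy-3-(3-methylbut-2-en-1-yl)benzaldehyde | CC(C)=CCc1cc(C=O)ccc1O | intermediate
9 | 4-[(tert-butyldimethylsilyl)oxy]-3-(3-methylbut-2-en-1-yl)benzaldehyde | CC(C)=CCc1cc(C=O)ccc1O[Si](C)(C)C(C)(C)C | intermediate
10 | trimethylsilyl 4,6-bis[(tert-butyldimethylsilyl)oxy]-3-(3-methylbut-2-en-1-yl)-2-[(trimethylsilyl)oxy]benzoate | C[Si](C)(C)OC(=O)c1c(O[Si](C)(C)C(C)(C)C)cc(O[Si](C)(C)C(C)(C)C)c(CC=C(C)C)c1O[Si](C)(C)C | intermediate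
11 | racemic 5,7-bis[(tert-butyldimethylsilyl)oxy]-2-{4-[(tert-butyldimethylsilyl)oxy]-3-(3-methylbut-2-en-1-yl)phenyl}-8-(3-methylbut-2-en-1-yl)-4H-1,3-benzodioxin-4-one | O=C1OC(c2ccc(O[Si](C)(C)C(C)(C)C)c(CC=C(C)C)c2)Oc2c(CC=C(C)C)c(O[Si](C)(C)C(C)(C)C)cc(O[Si](C)(C)C(C)(C)C)c12 | intermediate
12 | racemic 5,7-bis[(tert-butyldimethylsilyl)oxy]-2-{4-[(tert-butyldimethylsilyl)oxy]-3-(3-methylbut-2-en-1-yl)phenyl}-4-methylidene-8-(3-methylbut-2-en-1-yl)-4H-1,3-benzodioxine | C=C1OC(c2ccc(O[Si](C)(C)C(C)(C)C)c(CC=C(C)C)c2)Oc2c(CC=C(C)C)c(O[Si](C)(C)C(C)(C)C)cc(O[Si](C)(C)C(C)(C)C)c12 | intermediate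
13 | (2S)-5,7-bis[(tert-butyldimethylsilyl)oxy]-2-{4-[(tert-butyldimethylsilyl)oxy]-3-(3-methylbut-2-en-1-yl)phenyl}-8-(3-methylbut-2-en-1-yl)-2,3-dihydro-4H-chromen-4-one | CC(C)=CCc1cc([C@@H]2CC(=O)c3c(O[Si](C)(C)C(C)(C)C)cc(O[Si](C)(C)C(C)(C)C)c(CC=C(C)C)c3O2)ccc1O[Si](C)(C)C(C)(C)C | intermediate
14 | euchrestaflavanone A, (2S)-5,7-dihydroxy-2-[4-hydroxy-3-(3-methylbut-2-en-1-yl)phenyl]-8-(3-methylbut-2-en-1-yl)-2,3-dihydro-4H-chromen-4-one | CC(C)=CCc1cc([C@@H]2CC(=O)c3c(O)cc(O)c(CC=C(C)C)c3O2)ccc1O | target

**Step count**

Total: 10 steps. Longest linear sequence: 8 steps (steps 1, 2, 3, 4, 7, 8, 9, 10); steps 5 and 6 form the ring B branch.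

**Steps most likely to fail**

Step 9 (asymmetric O-to-C rearrangement). The ion pair may collapse with poor facial selectivity, or the ionised intermediate may be diverted by hydrolysis or by protonation of a prenyl alkene. The fallback uses known reactions, sets out from 12 and returns at 13. Mild hydrolysis of the enol acetal (PPTS, wet THF, rt) would give 1-{4,6-bis[(tert-butyldimethylsilyl)oxy]-2-hydroxy-3-(3-methylbut-2-en-1-yl)phenyl}ethan-1-one F1 together with aldehyde 9. The two would be recombined by pyrrolidine-mediated aldol condensation and oxa-Michael ring closure (pyrrolidine, MeCN, 50 °C) to racemic 5,7,4′-tri-O-TBS euchrestaflavanone A F2. Preparative HPLC on a chiral stationary phase (amylose tris(3,5-dimethylphenylcarbamate)) would then separate 13 from (2R)-5,7,4′-tri-O-TBS euchrestaflavanone A F3, which could be racemised by ring opening to the chalcone and recycled.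

Step 7 (union of the ring A acid and the ring B aldehyde). The Me3SiOTf-activated, electron-rich aldehyde may alkylate C5 of ring A in a Friedel–Crafts sense or oligomerise, and ring closure by the hindered O2 silyl ether may lag behind desilylation and decarboxylation of the acid. The fallback sets out from 9 (with 6) and returns at 11. Aldehyde 9 would be converted with HC(OMe)3 and PPTS (cat.) in MeOH into tert-butyl[4-(dimethoxymethyl)-2-(3-methylbut-2-en-1-yl)phenoxy]dimethylsilane F4. Free acid 6 would then be condensed with it by acid-catalysed acetal exchange (camphorsulfonic acid cat., 5 Å molecular sieves to take up methanol, CH2Cl2, rt). A preformed acetal under thermodynamic control thus replaces the free aldehyde and the silyl triflate.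

Step 3 (regioselective bis-silylation). Silylation may fail to discriminate between the two chelated hydroxyls or run on to the tris-silyl ether, which would send the prenyl group to C6 of the flavanone or block the acetal-forming hydroxyl. The fallback sets out from 2, bypasses steps 2 and 3, and returns at 5; regiochemistry is fixed by a sigmatropic shift and not by kinetic protection.
- Symmetrical 2 would be bis-silylated (TBSCl 2 equiv, imidazole, CH2Cl2, 0 °C) to allyl 4,6-bis[(tert-butyldimethylsilyl)oxy]-2-hydroxybenzoate F5, where O2 and O6 are equivalent.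
- The remaining hydroxyl would be alkylated with 2-methylbut-3-yn-2-yl methyl carbonate (CuCl2 cat., DBU, MeCN, 0 °C) to allyl 4,6-bis[(tert-butyldimethylsilyl)oxy]-2-[(2-methylbut-3-yn-2-yl)oxy]benzoate F6.
- Semihydrogenation (H2, Pd/CaCO3 poisoned with Pb(OAc)2, quinoline, EtOAc) would give allyl 4,6-bis[(tert-butyldimethylsilyl)oxy]-2-[(2-methylbut-3-en-2-yl)oxy]benzoate F7.
- Aromatic Claisen rearrangement (toluene, 110 °C) would move the allyl unit, with inversion to a prenyl group, to C3, the only free ortho carbon, giving 5.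

**Further compounds**

F1 | step 9 | 1-{4,6-bis[(tert-butyldimethylsilyl)oxy]-2-hydroxy-3-(3-methylbut-2-en-1-yl)phenyl}ethan-1-one | CC(=O)c1c(O[Si](C)(C)C(C)(C)C)cc(O[Si](C)(C)C(C)(C)C)c(CC=C(C)C)c1O
F2 | step 9 | racemic 5,7-bis[(tert-butyldimethylsilyl)oxy]-2-{4-[(tert-butyldimethylsilyl)oxy]-3-(3-methylbut-2-en-1-yl)phenyl}-8-(3-methylbut-2-en-1-yl)-2,3-dihydro-4H-chromen-4-one | CC(C)=CCc1cc(C2CC(=O)c3c(O[Si](C)(C)C(C)(C)C)cc(O[Si](C)(C)C(C)(C)C)c(CC=C(C)C)c3O2)ccc1O[Si](C)(C)C(C)(C)C
F3 | step 9 | (2R)-5,7-bis[(tert-butyldimethylsilyl)oxy]-2-{4-[(tert-butyldimethylsilyl)oxy]-3-(3-methylbut-2-en-1-yl)phenyl}-8-(3-methylbut-2-en-1-yl)-2,3-dihydro-4H-chromen-4-one | CC(C)=CCc1cc([C@H]2CC(=O)c3c(O[Si](C)(C)C(C)(C)C)cc(O[Si](C)(C)C(C)(C)C)c(CC=C(C)C)c3O2)ccc1O[Si](C)(C)C(C)(C)C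
F4 | step 7 | tert-butyl[4-(dimethoxymethyl)-2-(3-methylbut-2-en-1-yl)phenoxy]dimethylsilane | COC(OC)c1ccc(O[Si](C)(C)C(C)(C)C)c(CC=C(C)C)c1
F5 | step 3 | allyl 4,6-bis[(tert-butyldimethylsilyl)oxy]-2-hydroxybenzoate | C=CCOC(=O)c1c(O)cc(O[Si](C)(C)C(C)(C)C)cc1O[Si](C)(C)C(C)(C)C
F6 | step 3 | allyl 4,6-bis[(tert-butyldimethylsilyl)oxy]-2-[(2-methylbut-3-yn-2-yl)oxy]benzoate | C=CCOC(=O)c1c(OC(C)(C)C#C)cc(O[Si](C)(C)C(C)(C)C)cc1O[Si](C)(C)C(C)(C)C
F7 | step 3 | allyl 4,6-bis[(tert-butyldimethylsilyl)oxy]-2-[(2-methylbut-3-en-2-yl)oxy]benzoate | C=CCOC(=O)c1c(OC(C)(C)C=C)cc(O[Si](C)(C)C(C)(C)C)cc1O[Si](C)(C)C(C)(C)C
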